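All runs are simulated on assumed constants; scatter was added.

- A flat curve invites a fit with a slow rate constant or an equilibrium. Yet the oak run, this very flask followed so far, averages 23.0% from 3.00 min to 15.0 min, while the warmer maple run, with 2.4 mM of free catalyst against the same 1.3 mM of impurity, reads 48.7% at 4.00 min.

| flask | left-handed substrate | right-handed substrate | coupling partner | free catalyst | impurity | temperature | remark | time |
|---|---|---|---|---|---|---|---|---|
| oak | 0.050 M | 0.050 M | 0.15 M | 1.2 mM | 1.3 mM | −20 °C | the very flask that is asked about, followed so far |  |
| maple | 0.050 M | 0.050 M | 0.15 M | 2.4 mM | 1.3 mM | −14 °C | run made earlier |  |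
| flask | 0.050 M | 0.050 M | 0.150 M | 1.2 mM | 1.3 mM | −20 °C |  | 20 min |

| run | time / min | left-handed product / % |
|---|---|---|
| oak | 3.00 | 23.2 |
| oak | 6.00 | 24.9 |
| oak | 10.0 | 22.2 |
| oak | 12.0 | 23.1 |
| oak | 15.0 | 21.6 |
| maple | 0.833 | 45.0 |
| maple | 1.50 | 49.4 |
| maple | 2.50 | 48.4 |
| maple | 3.00 | 49.5 |
| maple | 4.00 | 48.7 |

(readings scatter by 1 percentage point)

1. left-handed product, in percent of the left-handed substrate and right-handed substrate together first charged, at 20 min
2. what to do for the largest gain in left-handed product; "none" if nothing gains more than 2 percentage points (dusk / summer / autumn / midnight / noon / none)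
3. left-handed product present, with what was taken out counted in, in percent of the left-handed substrate and right-handed substrate together first charged, after dusk
4. left-handed product present, with what was taken out counted in, in percent of the left-handed substrate and right-handed substrate together first charged, after summer

- dusk: change nothing and wait 6.0 min more
- summer: at 20 min raise the temperature by 15 K, then wait 6.0 min
- autumn: at 20 min add coupling partner, 50.0% of the amount charged, then wait 6.0 min
- midnight: at 20 min take out 90% of the left-handed product then present, then wait 6.0 min
- noon: at 20 min add free catalyst, 100% of the amount charged, then wait 6.0 min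

- free catalyst is single-handed; left-handed substrate and right-handed substrate are mirror images of each other, charged as a racemate, each of them at the stated concentration
- what is taken out of left-handed product is counted as made
- additions bring no volume worth counting

- The reckoning made here supposes that free catalyst consumes left-handed substrate and impurity each in proportion to its own concentration, and that impurity removes catalyst one for one. Oak then ends with 54.0% of its left-handed substrate and 7.69% of its impurity, which gives 0.240 as the halving ratio, the halvings of left-handed substrate per halving of impurity, a reading akin to a selectivity factor, for one temperature and one level of coupling partner.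
- Waiting (dusk): substrate halvings run alongside impurity halvings, and oak is already flat at 3.00 min, so this reckoning keeps 23.0% at 20 min and after dusk.
- Warming (summer) could shift a running competition, but the oak charge has less catalyst than impurity, so by hand the product stays at 23.0%, unless the loss reverses.
- Adding coupling partner (autumn) to this flask changes nothing by hand, since 0.150 M already stands above the 0.050 M of left-handed substrate and by this reckoning the halving count has stopped.
- Taking out product (midnight) would answer an equilibrium, but the maple run, 6.00 K warmer, reads more product than oak from the same substrate charges, so by hand it gains nothing.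
- Adding catalyst (noon) to this flask turns the balance round: 1.20 mM of fresh catalyst meets about 0.100 mM of impurity by this count, so by hand the product climbs towards 50.0%, the left-handed share of the charge.
- The forecast gives 23% now, 23% after dusk, 23% after summer and noon as the best choice, on the ground that “Impurity (1.3 mM) exceeds catalyst (1.2 mM) in oak, so all catalyst is probably poisoned”.
- The flask gives 22.9% now, 22.9% after dusk and 22.9% after summer, and noon is best with a gain of 27 percentage points, so the forecast held.

    coupling partner + catalyst intermediate A → free catalyst + left-handed product (k = 19.0 L mol⁻¹ s⁻¹, Ea = 40.0 kJ mol⁻¹)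
    coupling partner → decomposition product (k = 3.30 × 10⁻⁵ s⁻¹, Ea = 74.0 kJ mol⁻¹)
    free catalyst + right-handed substrate ⇌ catalyst intermediate B (K = 6.90 L mol⁻¹, k = 370 L mol⁻¹ s⁻¹, Ea = 38.0 kJ mol⁻¹, ΔH = −54.0 kJ mol⁻¹)
    coupling partner + catalyst intermediate B → free catalyst + right-handed product (k = 8.10 L mol⁻¹ s⁻¹, Ea = 38.0 kJ mol⁻¹)
    free catalyst + left-handed substrate ⇌ catalyst intermediate A (K = 28.0 L mol⁻¹, k = 480 L mol⁻¹ s⁻¹, Ea = 36.0 kJ mol⁻¹, ΔH = −13.0 kJ mol⁻¹)
    free catalyst + impurity → spent catalyst B (k = 190 L mol⁻¹ s⁻¹, Ea = 39.0 kJ mol⁻¹)
    coupling partner + free catalyst → spent catalyst A (k = 0.0760 L mol⁻¹ s⁻¹, Ea = 40.0 kJ mol⁻¹)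
    (constants at −20 °C)

- In this flask, half the turnover of free catalyst and left-handed substrate into catalyst intermediate A up to 20 min is done at 0.208 min, and half the decomposition of coupling partner up to 20 min at 9.86 min. Between 10.0 min and 20.0 min, left-handed product stays at 22.9% while coupling partner goes from 80.7% to 79.1%.
- At 20 min this flask holds 8.41% of its catalyst as spent catalyst A and 91.6% as spent catalyst B. Impurity stands at 15% of its charge, not 7.69%, and with 54% of the left-handed substrate left the halving ratio moves from 0.240 to 0.328.
- In the neighbour with 0.0052 M of impurity, one-for-one loss of catalyst leaves 76.9% of the impurity, so the ratio 0.328 leaves 91.8% of the left-handed substrate, or 4.10% of left-handed product. The computed flask gives 4.36%.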